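**Plan**

- Retrosynthesis: the C7 ketone is traced back to a benzylic alcohol and the C9 alcohol to an N-acyl oxazolidinone. The C8–O–C4' ether and the C7–O bond are then cut together, leaving an N-sinapoyl oxazolidinone and dihydroconiferyl alcohol. Last, the imide N–C9 bond is cut to sinapic acid and (R)-4-benzyl-2-oxazolidinone.
- Forward: sinapic acid is silylated at the phenol, joined to the auxiliary and desilylated. The free phenol is cross-coupled oxidatively with dihydroconiferyl alcohol at C8 and the quinone methide is hydrated at C7. Hydride cleavage of the imide and benzylic oxidation finish the chain. No ring is formed at any stage; both arenes are bought.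
- Enabling feature: ring A is a 4-hydroxy-3,5-dimethoxyphenyl unit with both ortho carbons blocked and conjugated through C7=C8 to the C9 acyl group. Its phenoxyl radical therefore reacts at C8, and the C9 carbonyl can hold a chiral imide next to the forming centre.
- Stereochemistry: C8, the only stereocentre of the target, is set in the coupling by the benzyl group of the magnesium-chelated (R)-oxazolidinone. C8 epimers are diastereomers at the imide stage and can be removed there. C7 is a passing centre.

Key step: step 4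

Remark: water is expected to add to both faces of C7 of the quinone methide; the erythro alcohol is drawn for the coupled imide and the derived triol, and the C7 epimer is carried along unseparated because the last step turns C7 into a carbonyl.

**Route**

Step 1
Reactants: 1 sinapic acid
Product: 3 (E)-3-[4-(tert-butyldimethylsilyloxy)-3,5-dimethoxyphenyl]prop-2-enoic acid, via bis-silyl ester 2 (not isolated)
Conditions: TBSCl (2.4 equiv), imidazole (5 equiv), DMF, rt; then AcOH/THF/H2O (3:1:1), rt
Reagents that add atoms: tert-butyldimethylsilyl chloride, CC(C)(C)[Si](C)(C)Cl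
Why: Silylation covers the phenol and the acid, and the silyl ester is far more labile than the hindered aryl silyl ether, so aqueous acetic acid should hydrolyse it selectively (silyl protection followed by selective silyl ester hydrolysis).

Step 2
Reactants: 3 (E)-3-[4-(tert-butyldimethylsilyloxy)-3,5-dimethoxyphenyl]prop-2-enoic acid; 4 (R)-4-benzyl-2-oxazolidinone
Product: 6 (R)-4-benzyl-3-[(E)-3-[4-(tert-butyldimethylsilyloxy)-3,5-dimethoxyphenyl]prop-2-enoyl]oxazolidin-2-one, via mixed pivalic anhydride 5 (not isolated)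
Conditions: PivCl (1.05 equiv), Et3N (2.5 equiv), THF, −20 °C; then LiCl (1.1 equiv), 4 (1.0 equiv), −20 °C to rt
Reagents that add atoms: none
Why: N-Acylation of the oxazolidinone through the mixed pivalic anhydride under LiCl/Et3N activation should occur at the less hindered cinnamoyl carbonyl, leaving the (E)-alkene and the auxiliary stereocentre untouched.

Step 3
Reactants: 6 (R)-4-benzyl-3-[(E)-3-[4-(tert-butyldimethylsilyloxy)-3,5-dimethoxyphenyl]prop-2-enoyl]oxazolidin-2-one
Product: 7 (R)-4-benzyl-3-[(E)-3-(4-hydroxy-3,5-dimethoxyphenyl)prop-2-enoyl]oxazolidin-2-one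
Conditions: Bu4NF (1.1 equiv), AcOH (1.2 equiv), THF, 0 °C
Reagents that add atoms: none
Why: Fluoride-mediated cleavage of the aryl silyl ether should be fast, and the acetic acid buffer keeps the liberated phenoxide from attacking the imide.

Step 4
Reactants: 7 (R)-4-benzyl-3-[(E)-3-(4-hydroxy-3,5-dimethoxyphenyl)prop-2-enoyl]oxazolidin-2-one; 8 dihydroconiferyl alcohol
Product: 10 (R)-4-benzyl-3-[(2R,3R)-3-hydroxy-3-(4-hydroxy-3,5-dimethoxyphenyl)-2-[4-(3-hydroxypropyl)-2-methoxyphenoxy]propanoyl]oxazolidin-2-one, via quinone methide 9 (not isolated)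
Conditions: Mg(ClO4)2 (1.2 equiv, premixed with 7), Ag2O (2 equiv), 8 (4 equiv), CH2Cl2/THF (9:1), 0 °C, dark, 7 added over 4 h; then cold filtration through Celite into THF/aq. citric acid (pH 3), 0 °C
Reagents that add atoms: water, O
Why: Proposed new method: Ag2O removes one electron and one proton from each phenol; the radical of 7 has its ortho carbons blocked by methoxyl groups and so reacts through C8, which recombines with the phenoxyl oxygen of 8 to give quinone methide 9, and acid-catalysed addition of water to C7 then restores aromatic ring A. The closest known reaction types are the racemic Ag2O or peroxidase 8–O–4' cross-couplings of hydroxycinnamates with phenols and the auxiliary-directed oxidative 8–8' and 8–5' dimerisations of hydroxycinnamoyl amides. No ring closes in this step. C8 is controlled by the auxiliary: Mg(ClO4)2 holds the two imide carbonyls syn and the enoyl unit s-cis, the benzyl group covers one face of C8 and the aryloxyl radical enters from the other, the sense known for alkylation of chelated Z-enolates, which with the (R)-auxiliary leads to the (2R) imide; C7 is not controlled and need not be. Cross-coupling has to beat 8–8' homodimerisation, which is addressed by a fourfold excess of 8 and slow addition of 7, and attack at the oxygen of 8 is favoured over 8–5' attack as in the coupling of side-chain radicals with guaiacyl units in lignin formation. Hydration must also outrun loss of the acidic H8 from 9, which would erase the new centre, so the coupling is run dry (Mg(ClO4)2 also binds the water released from Ag2O, and 9, having no free phenol, is safe from further oxidation) and water is supplied only together with mild acid once the silver has been filtered off.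

Step 5
Reactants: 10 (R)-4-benzyl-3-[(2R,3R)-3-hydroxy-3-(4-hydroxy-3,5-dimethoxyphenyl)-2-[4-(3-hydroxypropyl)-2-methoxyphenoxy]propanoyl]oxazolidin-2-one
Product: 11 (1R,2S)-1-(4-hydroxy-3,5-dimethoxyphenyl)-2-[4-(3-hydroxypropyl)-2-methoxyphenoxy]propane-1,3-diol
Conditions: LiBH4 (4 equiv), H2O (1 equiv), THF/Et2O, 0 °C; sat. aq. NH4Cl
Reagents that add atoms: none
Why: Reductive cleavage of an N-acyl oxazolidinone by LiBH4 at the exocyclic carbonyl should give the C9 alcohol and release the auxiliary; at 0 °C the C8 centre and the C7 alcohol are expected to survive.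

Step 6
Reactants: 11 (1R,2S)-1-(4-hydroxy-3,5-dimethoxyphenyl)-2-[4-(3-hydroxypropyl)-2-methoxyphenoxy]propane-1,3-diol
Product: 12 (2S)-3-hydroxy-1-(4-hydroxy-3,5-dimethoxyphenyl)-2-[4-(3-hydroxypropyl)-2-methoxyphenoxy]propan-1-one
Conditions: DDQ (1.1 equiv), 1,4-dioxane, rt, dark
Reagents that add atoms: none
Why: DDQ dehydrogenation is selective for a benzylic alcohol para to a free phenol (hydride loss from C7 assisted by the ring A hydroxyl), so the two primary alcohols and the benzylic CH2 of ring B should stay intact, and the near-neutral medium should leave C8 unchanged.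

**Compound list**

1 | sinapic acid | COc1cc(/C=C/C(=O)O)cc(OC)c1O | starting material
2 | tert-butyldimethylsilyl (E)-3-[4-(tert-butyldimethylsilyloxy)-3,5-dimethoxyphenyl]prop-2-enoate (bis-silyl ester) | COc1cc(/C=C/C(=O)O[Si](C)(C)C(C)(C)C)cc(OC)c1O[Si](C)(C)C(C)(C)C | intermediate
3 | (E)-3-[4-(tert-butyldimethylsilyloxy)-3,5-dimethoxyphenyl]prop-2-enoic acid | COc1cc(/C=C/C(=O)O)cc(OC)c1O[Si](C)(C)C(C)(C)C | intermediate
4 | (R)-4-benzyl-2-oxazolidinone | O=C1N[C@H](Cc2ccccc2)CO1 | starting material
5 | (E)-3-[4-(tert-butyldimethylsilyloxy)-3,5-dimethoxyphenyl]prop-2-enoic pivalic anhydride (mixed pivalic anhydride) | COc1cc(/C=C/C(=O)OC(=O)C(C)(C)C)cc(OC)c1O[Si](C)(C)C(C)(C)C | intermediate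
6 | (R)-4-benzyl-3-[(E)-3-[4-(tert-butyldimethylsilyloxy)-3,5-dimethoxyphenyl]prop-2-enoyl]oxazolidin-2-one | COc1cc(/C=C/C(=O)N2[C@H](Cc3ccccc3)COC2=O)cc(OC)c1O[Si](C)(C)C(C)(C)C | intermediate
7 | (R)-4-benzyl-3-[(E)-3-(4-hydroxy-3,5-dimethoxyphenyl)prop-2-enoyl]oxazolidin-2-one | COc1cc(/C=C/C(=O)N2[C@H](Cc3ccccc3)COC2=O)cc(OC)c1O | intermediate
8 | dihydroconiferyl alcohol, 4-(3-hydroxypropyl)-2-methoxyphenol | COc1cc(CCCO)ccc1O | starting material
9 | quinone methide, (R)-4-benzyl-3-[(2R)-3-(3,5-dimethoxy-4-oxocyclohexa-2,5-dien-1-ylidene)-2-[4-(3-hydroxypropyl)-2-methoxyphenoxy]propanoyl]oxazolidin-2-one | O=C1C(OC)=CC(=C[C@@H](Oc2ccc(CCCO)cc2OC)C(=O)N2[C@H](Cc3ccccc3)COC2=O)C=C1OC | intermediate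
10 | (R)-4-benzyl-3-[(2R,3R)-3-hydroxy-3-(4-hydroxy-3,5-dimethoxyphenyl)-2-[4-(3-hydroxypropyl)-2-methoxyphenoxy]propanoyl]oxazolidin-2-one (erythro) | COc1cc(CCCO)ccc1O[C@@H](C(=O)N1[C@H](Cc2ccccc2)COC1=O)[C@H](O)c1cc(OC)c(O)c(OC)c1 | intermediate
11 | (1R,2S)-1-(4-hydroxy-3,5-dimethoxyphenyl)-2-[4-(3-hydroxypropyl)-2-methoxyphenoxy]propane-1,3-diol (erythro) | COc1cc(CCCO)ccc1O[C@@H](CO)[C@H](O)c1cc(OC)c(O)c(OC)c1 | intermediate
12 | (2S)-3-hydroxy-1-(4-hydroxy-3,5-dimethoxyphenyl)-2-[4-(3-hydroxypropyl)-2-methoxyphenoxy]propan-1-one | COc1cc(CCCO)ccc1O[C@@H](CO)C(=O)c1cc(OC)c(O)c(OC)c1 | target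

**Count and risks**

Total step count: 6. Longest linear sequence: 6 steps (1 to 12).

Steps most likely to fail:

Step 4. The risks are homocoupling of the sinapoyl radical outpacing cross-coupling, tautomerisation of 9 by loss of H8 before water is supplied, and weak facial discrimination if the excess phenol displaces the imide from magnesium. The fallback builds the same C8–O and C7–O pattern by a boron aldol reaction and sets out from 4 and 8. Compound 4 is N-acylated with bromoacetyl bromide (n-BuLi, THF, −78 °C) to (R)-4-benzyl-3-(2-bromoacetyl)oxazolidin-2-one F1. The phenol of 8 displaces the bromide (K2CO3, acetone) to give (R)-4-benzyl-3-[2-[4-(3-hydroxypropyl)-2-methoxyphenoxy]acetyl]oxazolidin-2-one F2, and its primary alcohol is silylated (TBSCl, imidazole) to the silyl ether F3. Syringaldehyde is silylated to 4-(tert-butyldimethylsilyloxy)-3,5-dimethoxybenzaldehyde F4. The dibutylboron Z-enolate of F3 (Bu2BOTf, i-Pr2NEt, CH2Cl2, −78 °C) should add to F4 to give the syn aldol adduct F5, which has the C8 configuration of 10 because the same (R)-auxiliary directs it. Bu4NF/AcOH removes both silyl groups to give the threo imide F6, the C7 epimer of 10. LiBH4 as in step 5 gives the threo triol F7, and DDQ as in step 6 brings the fallback back to the route at 12.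

Step 6. The risks are epimerisation of C8 once it sits next to the aryl ketone, and oxidation or oxidative cyclisation at the benzylic CH2 of ring B. The fallback sets out from 11 and swaps the phenol-directed dehydrogenation for a protected alcohol oxidation. TBSCl (3.3 equiv) and imidazole should silylate the phenol and the two primary alcohols and leave the hindered secondary benzylic alcohol free, giving the tris-silyl ether F10. Dess–Martin oxidation (NaHCO3, CH2Cl2) gives the tris-silyl ketone F11, and HF·pyridine in THF at 0 °C removes the silyl groups without base, coming back to the route at 12.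

Step 5. The risks are retro-aldol cleavage of the C7–C8 bond, or loss of the C7 hydroxyl through a quinone methide and hydride capture, once the phenol and the C7 alcohol are deprotonated by the hydride reagent. The fallback sets out from 10 and masks the three hydroxyl groups first. Et3SiOTf and 2,6-lutidine (CH2Cl2, −78 °C) give the tris(triethylsilyl) ether F8. LiBH4 then cleaves the imide to the C9 alcohol F9, and HF·pyridine removes the silyl groups, coming back to the route at 11.

**Further compounds**

F1 | step 4 | (R)-4-benzyl-3-(2-bromoacetyl)oxazolidin-2-one | O=C(CBr)N1[C@H](Cc2ccccc2)COC1=O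
F2 | step 4 | (R)-4-benzyl-3-[2-[4-(3-hydroxypropyl)-2-methoxyphenoxy]acetyl]oxazolidin-2-one | COc1cc(CCCO)ccc1OCC(=O)N1[C@H](Cc2ccccc2)COC1=O
F3 | step 4 | (R)-4-benzyl-3-[2-[4-[3-(tert-butyldimethylsilyloxy)propyl]-2-methoxyphenoxy]acetyl]oxazolidin-2-one | COc1cc(CCCO[Si](C)(C)C(C)(C)C)ccc1OCC(=O)N1[C@H](Cc2ccccc2)COC1=O
F4 | step 4 | 4-(tert-butyldimethylsilyloxy)-3,5-dimethoxybenzaldehyde | COc1cc(C=O)cc(OC)c1O[Si](C)(C)C(C)(C)C
F5 | step 4 | (R)-4-benzyl-3-[(2R,3S)-3-[4-(tert-butyldimethylsilyloxy)-3,5-dimethoxyphenyl]-2-[4-[3-(tert-butyldimethylsilyloxy)propyl]-2-methoxyphenoxy]-3-hydroxypropanoyl]oxazolidin-2-one | COc1cc(CCCO[Si](C)(C)C(C)(C)C)ccc1O[C@@H](C(=O)N1[C@H](Cc2ccccc2)COC1=O)[C@@H](O)c1cc(OC)c(O[Si](C)(C)C(C)(C)C)c(OC)c1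
F6 | step 4 | (R)-4-benzyl-3-[(2R,3S)-3-hydroxy-3-(4-hydroxy-3,5-dimethoxyphenyl)-2-[4-(3-hydroxypropyl)-2-methoxyphenoxy]propanoyl]oxazolidin-2-one (threo) | COc1cc(CCCO)ccc1O[C@@H](C(=O)N1[C@H](Cc2ccccc2)COC1=O)[C@@H](O)c1cc(OC)c(O)c(OC)c1
F7 | step 4 | (1S,2S)-1-(4-hydroxy-3,5-dimethoxyphenyl)-2-[4-(3-hydroxypropyl)-2-methoxyphenoxy]propane-1,3-diol (threo) | COc1cc(CCCO)ccc1O[C@@H](CO)[C@@H](O)c1cc(OC)c(O)c(OC)c1
F8 | step 5 | tris(triethylsilyl) ether of 10 at the ring A phenol, the C7 hydroxyl and the propanol hydroxyl | COc1cc(CCCO[Si](CC)(CC)CC)ccc1O[C@@H](C(=O)N1[C@H](Cc2ccccc2)COC1=O)[C@H](O[Si](CC)(CC)CC)c1cc(OC)c(O[Si](CC)(CC)CC)c(OC)c1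
F9 | step 5 | tris(triethylsilyl) ether of 11 with free C9 hydroxyl | COc1cc(CCCO[Si](CC)(CC)CC)ccc1O[C@@H](CO)[C@H](O[Si](CC)(CC)CC)c1cc(OC)c(O[Si](CC)(CC)CC)c(OC)c1
F10 | step 6 | tris(tert-butyldimethylsilyl) ether of 11 at the ring A phenol and both primary hydroxyls | COc1cc(CCCO[Si](C)(C)C(C)(C)C)ccc1O[C@@H](CO[Si](C)(C)C(C)(C)C)[C@H](O)c1cc(OC)c(O[Si](C)(C)C(C)(C)C)c(OC)c1
F11 | step 6 | tris(tert-butyldimethylsilyl) ether of 12 | COc1cc(CCCO[Si](C)(C)C(C)(C)C)ccc1O[C@@H](CO[Si](C)(C)C(C)(C)C)C(=O)c1cc(OC)c(O[Si](C)(C)C(C)(C)C)c(OC)c1
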